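**Plan**

- Numbering: ring A is the aromatic ring of the chroman (C4a–C8a, ketone on C6). Ring B is C1'–C6', with the ketone chain on C1', prenyl on C3' and OH on C4'. The target is achiral; the two stereocentres that appear in step 8 vanish when ring B is aromatised.
- Enabling feature: ring B is a para-alkylphenol with one ortho substituent (C1' alkyl, C3' prenyl, C4' OH), i.e. the aromatised form of a 4-alkyl-2-prenylcyclohex-2-enone. The retrosynthesis cuts C1'–C6' (Michael addition) and C2'=C3' (aldol condensation), giving an aldehyde that holds C1', C2' and ring A, and a vinyl ketone that holds C3'–C6' with the prenyl group.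
- Reinforcement: the vinyl ketone carries PhS on C5', so aromatisation becomes a sulfoxide elimination at a fixed carbon. Enolate-based dehydrogenation could not tell the ring ketone from the aryl ketone, and iodine, quinone or divalent palladium oxidants would threaten the prenyl/phenol pair or ring A.
- Ring A side: the C6–C(=O) bond is cut to an aryllithium and δ-valerolactone, the pyran ring to phloroglucinol and isoprene.
- Forward order: pyran ring on phloroglucinol, MOM protection, C6 acylation, oxidation to the keto-aldehyde (steps 1–4); sulfanyl vinyl ketone (steps 5–7); ring B by annulation (step 8), aromatisation (step 9), deprotection (step 10).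

Key step: step 8

Assumption: lithiation of 4 is taken to occur at C6, the only ring position flanked by two MOM ethers.

**Route**

Step 1
Reactants: 1 phloroglucinol (benzene-1,3,5-triol); 2 isoprene (2-methylbuta-1,3-diene)
Product: 3 2,2-dimethylchroman-5,7-diol
Conditions: Amberlyst 15, THF–heptane, 65 °C, 1 in threefold excess
Reagents that add atoms: none
Why: Acid-catalysed Friedel–Crafts prenylation of the very nucleophilic ring followed by Markovnikov cycloetherification of the prenyl double bond by the adjacent hydroxyl should close the dimethylpyran ring, and the threefold symmetry of 1 (kept in excess to suppress a second annulation) allows only one mono-chroman.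

Step 2
Reactants: 3 2,2-dimethylchroman-5,7-diol
Product: 4 5,7-bis(methoxymethoxy)-2,2-dimethylchroman
Conditions: NaH, MOMCl, DMF, 0 °C → rt
Reagents that add atoms: chloromethyl methyl ether, COCCl
Why: Williamson-type O-alkylation of both phenoxides with the hard electrophile MOMCl masks the acidic hydroxyls for the basic steps that follow and installs the two directing groups for step 3.

Step 3
Reactants: 4 5,7-bis(methoxymethoxy)-2,2-dimethylchroman; 5 δ-valerolactone (tetrahydro-2H-pyran-2-one)
Product: 7 1-[5,7-bis(methoxymethoxy)-2,2-dimethylchroman-6-yl]-5-hydroxypentan-1-one, via aryllithium 6 (not isolated)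
Conditions: n-BuLi, THF, 0 °C; then 5, −78 → 0 °C; H2O
Reagents that add atoms: none
Why: Directed ortho-metalation should take C6–H, the only hydrogen between two lithium-coordinating MOM ethers, and ring-opening acylation of the lactone by the aryllithium (nucleophilic acyl substitution) gives the hydroxy ketone, whose two ortho substituents shield it from a second addition.

Step 4
Reactants: 7 1-[5,7-bis(methoxymethoxy)-2,2-dimethylchroman-6-yl]-5-hydroxypentan-1-one
Product: 8 5-[5,7-bis(methoxymethoxy)-2,2-dimethylchroman-6-yl]-5-oxopentanal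
Conditions: TEMPO (cat.), PhI(OAc)2, CH2Cl2, rt
Reagents that add atoms: none
Why: Oxoammonium-mediated (TEMPO) oxidation of the primary alcohol stops at the aldehyde under anhydrous conditions and leaves the aryl ketone, the MOM acetals and the electron-rich ring untouched.

Step 5
Reactants: 9 thiophenol (benzenethiol); 10 2-chloro-N-methoxy-N-methylacetamide
Product: 11 N-methoxy-N-methyl-2-(phenylsulfanyl)acetamide
Conditions: K2CO3, acetone, rt
Reagents that add atoms: none
Why: SN2 displacement of the carbonyl-activated primary chloride by the thiolate is a standard thioether synthesis.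

Step 6
Reactants: 11 N-methoxy-N-methyl-2-(phenylsulfanyl)acetamide; 12 5-bromo-2-methylpent-2-ene
Product: 14 6-methyl-1-(phenylsulfanyl)hept-5-en-2-one, via Grignard reagent 13 (not isolated)
Conditions: Mg, THF, rt (forms 13); then 11, 0 °C; 1 M HCl
Reagents that add atoms: none
Why: Weinreb ketone synthesis, in which the magnesium chelate of the N-methoxy-N-methyl amide holds the tetrahedral adduct until work-up, delivers the ketone after a single addition with sulfur fixed on the methylene next to the carbonyl.

Step 7
Reactants: 14 6-methyl-1-(phenylsulfanyl)hept-5-en-2-one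
Product: 16 7-methyl-2-(phenylsulfanyl)octa-1,6-dien-3-one, via Mannich base 15 (not isolated)
Conditions: (CH2O)n, PhNHMe·CF3CO2H, THF, reflux
Reagents that add atoms: formaldehyde (as paraformaldehyde), C=O
Why: Mannich-type α-methylenation should occur on the sulfur-bearing methylene, the more acidic and more readily enolised side of the ketone, and β-elimination of N-methylaniline from the Mannich base gives the 2-sulfanyl enone, which is used directly.

Step 8
Reactants: 8 5-[5,7-bis(methoxymethoxy)-2,2-dimethylchroman-6-yl]-5-oxopentanal; 16 7-methyl-2-(phenylsulfanyl)octa-1,6-dien-3-one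
Product: 18 4-{3-[5,7-bis(methoxymethoxy)-2,2-dimethylchroman-6-yl]-3-oxopropyl}-2-(3-methylbut-2-en-1-yl)-6-(phenylsulfanyl)cyclohex-2-en-1-one (mixture of racemic diastereomers), via Michael adduct 17 (not isolated)
Conditions: Et2NH (30 mol %), MeCN, rt; then piperidine, AcOH, toluene, 70 °C
Reagents that add atoms: none
Why: Et2NH condenses only with the aldehyde of 8 and the enamine adds through C1' to the unsubstituted terminus (C6') of enone 16, hydrolysis giving keto-aldehyde 17; piperidinium acetate then mediates aldol addition of the ketone α'-methylene (C3', the carbon carrying the prenyl chain) to the aldehyde carbon (C2') and E1cB dehydration to the C2'=C3' enone. The closest known reaction type is the Robinson annulation in its amine-catalysed aldehyde/vinyl ketone form, and 2-arylsulfanyl vinyl ketones are known acceptors for Michael–aldol annulations that lead to phenols. The six-membered ring closes in a 6-(enolendo)-exo-trig aldol. The two stereocentres (C1' and C5') form without control as a mixture of racemic diastereomers, which is accepted because both carbons become sp2 in step 9. The step needs enamine formation at the aldehyde only and closure through C3' only: the aryl ketone, flanked by two ortho MOM ethers, does not condense with the amine, and aldol closure through the sulfur-bearing carbon or the aldehyde α-carbon would give four-membered rings. The sulfur substituent is there because 18 holds two enolisable ketones, so the unsaturation needed for aromatisation could not be introduced regioselectively by enolate chemistry after the annulation.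

Step 9
Reactants: 18 4-{3-[5,7-bis(methoxymethoxy)-2,2-dimethylchroman-6-yl]-3-oxopropyl}-2-(3-methylbut-2-en-1-yl)-6-(phenylsulfanyl)cyclohex-2-en-1-one
Product: 21 1-[5,7-bis(methoxymethoxy)-2,2-dimethylchroman-6-yl]-3-[4-hydroxy-3-(3-methylbut-2-en-1-yl)phenyl]propan-1-one, via sulfoxide 19 (not isolated), via cyclohexadienone 20 (not isolated)
Conditions: mCPBA (1.0 equiv), CH2Cl2, −78 °C; then pyridine, toluene, 80 °C
Reagents that add atoms: none
Why: S-oxidation, much faster than epoxidation of the trisubstituted alkene at −78 °C, followed by thermal syn-elimination of benzenesulfenic acid (sulfoxide elimination), which can only take a C6' hydrogen, gives the cross-conjugated dienone whose C1' hydrogen tautomerises to the phenol without any oxidant that could touch the prenyl group or ring A.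

Step 10
Reactants: 21 1-[5,7-bis(methoxymethoxy)-2,2-dimethylchroman-6-yl]-3-[4-hydroxy-3-(3-methylbut-2-en-1-yl)phenyl]propan-1-one
Product: 22 1-(5,7-dihydroxy-2,2-dimethylchroman-6-yl)-3-[4-hydroxy-3-(3-methylbut-2-en-1-yl)phenyl]propan-1-one (target)
Conditions: 3 M HCl, MeOH, rt
Reagents that add atoms: none
Why: Acid-catalysed acetal methanolysis (MOM cleavage) is fast for ethers ortho to the ketone, and dilute acid at room temperature is chosen so that the ring B phenol does not add to the prenyl double bond.

**Compound list**

1 | phloroglucinol (benzene-1,3,5-triol) | Oc1cc(O)cc(O)c1 | starting material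
2 | isoprene (2-methylbuta-1,3-diene) | C=CC(C)=C | starting material
3 | 2,2-dimethylchroman-5,7-diol | CC1(C)CCc2c(O)cc(O)cc2O1 | intermediate
4 | 5,7-bis(methoxymethoxy)-2,2-dimethylchroman | CC1(C)CCc2c(OCOC)cc(OCOC)cc2O1 | intermediate
5 | δ-valerolactone (tetrahydro-2H-pyran-2-one) | O=C1CCCCO1 | starting material
6 | [5,7-bis(methoxymethoxy)-2,2-dimethylchroman-6-yl]lithium (formed in the flask, not isolated) | [Li]c1c(OCOC)cc2OC(C)(C)CCc2c1OCOC | intermediate
7 | 1-[5,7-bis(methoxymethoxy)-2,2-dimethylchroman-6-yl]-5-hydroxypentan-1-one | OCCCCC(=O)c1c(OCOC)cc2OC(C)(C)CCc2c1OCOC | intermediate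
8 | 5-[5,7-bis(methoxymethoxy)-2,2-dimethylchroman-6-yl]-5-oxopentanal | O=CCCCC(=O)c1c(OCOC)cc2OC(C)(C)CCc2c1OCOC | intermediate
9 | thiophenol (benzenethiol) | Sc1ccccc1 | starting material
10 | 2-chloro-N-methoxy-N-methylacetamide | CON(C)C(=O)CCl | starting material
11 | N-methoxy-N-methyl-2-(phenylsulfanyl)acetamide | CON(C)C(=O)CSc1ccccc1 | intermediate
12 | 5-bromo-2-methylpent-2-ene | CC(C)=CCCBr | starting material
13 | (4-methylpent-3-en-1-yl)magnesium bromide (formed in the flask, not isolated) | CC(C)=CCC[Mg]Br | intermediate
14 | 6-methyl-1-(phenylsulfanyl)hept-5-en-2-one | CC(C)=CCCC(=O)CSc1ccccc1 | intermediate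
15 | 7-methyl-1-[methyl(phenyl)amino]-2-(phenylsulfanyl)oct-6-en-3-one, racemic (formed in the flask, not isolated) | CC(C)=CCCC(=O)C(CN(C)c1ccccc1)Sc1ccccc1 | intermediate
16 | 7-methyl-2-(phenylsulfanyl)octa-1,6-dien-3-one | C=C(Sc1ccccc1)C(=O)CCC=C(C)C | intermediate
17 | 2-{3-[5,7-bis(methoxymethoxy)-2,2-dimethylchroman-6-yl]-3-oxopropyl}-9-methyl-5-oxo-4-(phenylsulfanyl)dec-8-enal, mixture of racemic diastereomers (formed in the flask, not isolated) | CC(C)=CCCC(=O)C(CC(C=O)CCC(=O)c1c(OCOC)cc2OC(C)(C)CCc2c1OCOC)Sc1ccccc1 | intermediate
18 | 4-{3-[5,7-bis(methoxymethoxy)-2,2-dimethylchroman-6-yl]-3-oxopropyl}-2-(3-methylbut-2-en-1-yl)-6-(phenylsulfanyl)cyclohex-2-en-1-one, mixture of racemic diastereomers at C4 and C6 | CC(C)=CCC1=CC(CCC(=O)c2c(OCOC)cc3OC(C)(C)CCc3c2OCOC)CC(Sc2ccccc2)C1=O | intermediate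
19 | 4-{3-[5,7-bis(methoxymethoxy)-2,2-dimethylchroman-6-yl]-3-oxopropyl}-2-(3-methylbut-2-en-1-yl)-6-(phenylsulfinyl)cyclohex-2-en-1-one, mixture of diastereomers at C4, C6 and S (formed in the flask, not isolated) | CC(C)=CCC1=CC(CCC(=O)c2c(OCOC)cc3OC(C)(C)CCc3c2OCOC)CC(S(=O)c2ccccc2)C1=O | intermediate
20 | 4-{3-[5,7-bis(methoxymethoxy)-2,2-dimethylchroman-6-yl]-3-oxopropyl}-2-(3-methylbut-2-en-1-yl)cyclohexa-2,5-dien-1-one, racemic at C4 (formed in the flask, not isolated) | CC(C)=CCC1=CC(CCC(=O)c2c(OCOC)cc3OC(C)(C)CCc3c2OCOC)C=CC1=O | intermediate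
21 | 1-[5,7-bis(methoxymethoxy)-2,2-dimethylchroman-6-yl]-3-[4-hydroxy-3-(3-methylbut-2-en-1-yl)phenyl]propan-1-one (achiral) | CC(C)=CCc1cc(CCC(=O)c2c(OCOC)cc3OC(C)(C)CCc3c2OCOC)ccc1O | intermediate
22 | 1-(5,7-dihydroxy-2,2-dimethylchroman-6-yl)-3-[4-hydroxy-3-(3-methylbut-2-en-1-yl)phenyl]propan-1-one (achiral, no stereocentre) | CC(C)=CCc1cc(CCC(=O)c2c(O)cc3c(c2O)CCC(C)(C)O3)ccc1O | target

**Step count and risks**

Total: 10 steps. Longest linear sequence: 7 steps (1, 2, 3, 4, 8, 9, 10 from phloroglucinol); the vinyl ketone branch (steps 5–7) joins at step 8.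

Steps most likely to fail:

Step 8 (annulation). The enamine addition to the α-substituted, captodative acceptor may be slow or reversible, so that self-aldol condensation of 8 and oligomerisation of 16 take over. Fallback with reversed polarity: starting from 8, α-methylenation with aqueous formaldehyde and pyrrolidinium propanoate (i-PrOH, 45 °C) should give 5-[5,7-bis(methoxymethoxy)-2,2-dimethylchroman-6-yl]-2-methylidene-5-oxopentanal F1. Ketone 14, whose sulfur-bearing methylene is a soft carbon acid, is then added to F1 with catalytic DBU in THF. This forms C5'–C6' instead of C1'–C6' and gives the same keto-aldehyde 17, now isolated. Ring closure with piperidinium acetate in toluene returns to the route at 18; enone 16 is not needed on this path.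

Step 7 (α-methylenation). A second Mannich/Michael event (methylene-bridged dimer) or polymerisation of the reactive enone may occur while it forms at reflux. Fallback by a stepwise route to the same enone: starting from 14, C-methylation at the sulfur-bearing carbon (NaH, MeI, THF, 0 °C) would give 7-methyl-2-(phenylsulfanyl)oct-6-en-3-one F2. Chlorination of the sulfide with N-chlorosuccinimide (CH2Cl2, 0 °C) places chlorine on the same carbon to give 2-chloro-7-methyl-2-(phenylsulfanyl)oct-6-en-3-one F3. Dehydrochlorination with Et3N at room temperature, which can only take a methyl hydrogen, comes back to the route at 16 under conditions mild enough to avoid oligomerisation.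

Step 3 (metalation/acylation). Deprotonation may be diverted to C8 (between the 7-MOM ether and the ring oxygen), or the aryllithium may enolise the lactone instead of adding. Fallback that fixes the regiochemistry by O-alkylation instead of metalation: starting from 1, Friedel–Crafts acylation with 5-chloropentanoyl chloride (AlCl3, nitrobenzene) would give 5-chloro-1-(2,4,6-trihydroxyphenyl)pentan-1-one F4. The one hydroxyl not hydrogen-bonded to the ketone (para) is alkylated with 3-chloro-3-methylbut-1-yne (CuCl2 cat., DBU, MeCN, 0 °C) to 5-chloro-1-{2,6-dihydroxy-4-[(2-methylbut-3-yn-2-yl)oxy]phenyl}pentan-1-one F5. Aromatic Claisen rearrangement and electrocyclisation (xylene, 140 °C) at either of the two equivalent ortho carbons gives 5-chloro-1-(5,7-dihydroxy-2,2-dimethyl-2H-chromen-6-yl)pentan-1-one F6, with the ring oxygen necessarily para to the ketone. Hydrogenation (H2, Pd/C, EtOAc) gives 5-chloro-1-(5,7-dihydroxy-2,2-dimethylchroman-6-yl)pentan-1-one F7, and MOM protection (NaH, MOMCl, DMF) gives 1-[5,7-bis(methoxymethoxy)-2,2-dimethylchroman-6-yl]-5-chloropentan-1-one F8. Kornblum oxidation of the primary chloride (NaI, NaHCO3, DMSO, 100 °C) returns to the route at 8.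

Further compounds
F1 | step 8 | 5-[5,7-bis(methoxymethoxy)-2,2-dimethylchroman-6-yl]-2-methylidene-5-oxopentanal | C=C(C=O)CCC(=O)c1c(OCOC)cc2OC(C)(C)CCc2c1OCOC
F2 | step 7 | 7-methyl-2-(phenylsulfanyl)oct-6-en-3-one (racemic) | CC(Sc1ccccc1)C(=O)CCC=C(C)C
F3 | step 7 | 2-chloro-7-methyl-2-(phenylsulfanyl)oct-6-en-3-one (racemic) | CC(Cl)(Sc1ccccc1)C(=O)CCC=C(C)C
F4 | step 3 | 5-chloro-1-(2,4,6-trihydroxyphenyl)pentan-1-one | O=C(CCCCCl)c1c(O)cc(O)cc1O
F5 | step 3 | 5-chloro-1-{2,6-dihydroxy-4-[(2-methylbut-3-yn-2-yl)oxy]phenyl}pentan-1-one | C#CC(C)(C)Oc1cc(O)c(C(=O)CCCCCl)c(O)c1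
F6 | step 3 | 5-chloro-1-(5,7-dihydroxy-2,2-dimethyl-2H-chromen-6-yl)pentan-1-one | CC1(C)C=Cc2c(O)c(C(=O)CCCCCl)c(O)cc2O1
F7 | step 3 | 5-chloro-1-(5,7-dihydroxy-2,2-dimethylchroman-6-yl)pentan-1-one | CC1(C)CCc2c(O)c(C(=O)CCCCCl)c(O)cc2O1
F8 | step 3 | 1-[5,7-bis(methoxymethoxy)-2,2-dimethylchroman-6-yl]-5-chloropentan-1-one | CC1(C)CCc2c(OCOC)c(C(=O)CCCCCl)c(OCOC)cc2O1
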